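**Retrosynthetic overview**

1. The target comes from its 7-acetate 18, made by Perkin–Oglialoro condensation of chromanylacetic acid 16 with 2,4-dihydroxy-6-methoxybenzaldehyde 17; this forms the coumarin C3=C4 bond and the lactone O1–C2 bond, so the pyranone ring is closed last.
2. Acid 16 comes from chlorochromene 12 by Negishi-type α-arylation (C6–CH2 bond), hydrogenation of the chromene C3=C4 bond and ester cleavage.
3. Key disconnection: the pyran ring of the chroman is opened at C4–C4a and O1–C8a. Chromene 12 arises from 4-chloro-3-methoxybenzyne 9 and prenal 8 by formal [2+2] addition of the C=O group, 4π ring opening and oxa-6π closure; the ring is delivered at the chromene oxidation level.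
4. Enabling feature: the methoxy group on C5 of the chroman benzene ring sits next to C4a. In the aryne C4a≡C8a it sends the carbonyl oxygen to C8a and the carbanion to C4a; the gem-dimethyl C2 with its C3–C4 chain maps exactly onto prenal.
5. Ring order: chroman benzene ring (bought as phenol 1), then pyran ring (step 4), then pyranone ring (step 8) onto the coumarin benzene ring bought as 17.

Key step: step 4

Remark: the target has no stereocentre and no stereogenic double bond, so no step has to control configuration. Compounds 1, 8, 13 and 17 are taken as catalogue compounds.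

**Route**

Step 1
Reactants: 1 4-chloro-3-methoxyphenol
Product: 2 4-chloro-3-methoxyphenyl N-isopropylcarbamate
Conditions: i-PrNCO, Et3N (cat.), CH2Cl2, 25 °C
Reagents that add atoms: isopropyl isocyanate, CC(C)N=C=O
Why: Base-catalysed addition of the phenol O–H to the isocyanate (carbamoylation) is clean and installs a directing group that mild base can remove later.

Step 2
Reactants: 2 4-chloro-3-methoxyphenyl N-isopropylcarbamate
Product: 5 4-chloro-3-methoxy-2-(trimethylsilyl)phenyl N-isopropylcarbamate, via N-TBS carbamate 3 (not isolated), via C-silylated N-TBS carbamate 4 (not isolated)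
Conditions: TBSOTf, TMEDA, Et2O, 0→25 °C; then TMEDA, n-BuLi, −78 °C; Me3SiCl, −78→25 °C; aq. NaHSO4
Reagents that add atoms: chlorotrimethylsilane, C[Si](C)(C)Cl; tert-butyldimethylsilyl triflate, CC(C)(C)[Si](C)(C)OS(=O)(=O)C(F)(F)F (its silyl group stays only in 3 and 4 and is lost on work-up)
Why: Directed ortho-metalation: after in situ N-silylation the carbamate and the C3 methoxy group jointly acidify C2 between them, the aryllithium is trapped by Me3SiCl, and the aryl chloride is inert to n-BuLi at −78 °C and meta to the lithiated carbon, so no elimination can occur.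

Step 3
Reactants: 5 4-chloro-3-methoxy-2-(trimethylsilyl)phenyl N-isopropylcarbamate
Product: 7 4-chloro-3-methoxy-2-(trimethylsilyl)phenyl trifluoromethanesulfonate, via silylphenol 6 (not isolated)
Conditions: Et2NH, DBU, MeCN, 40 °C; then PhNTf2, 25 °C
Reagents that add atoms: N-phenylbis(trifluoromethanesulfonimide), O=S(=O)(N(c1ccccc1)S(=O)(=O)C(F)(F)F)C(F)(F)F
Why: DBU deprotonates the carbamate N–H, the phenoxide is expelled (E1cB) while Et2NH scavenges the isocyanate, and the phenoxide is sulfonylated by PhNTf2 in the same pot to give the o-silylaryl triflate.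

Step 4
Reactants: 7 4-chloro-3-methoxy-2-(trimethylsilyl)phenyl trifluoromethanesulfonate; 8 3-methylbut-2-enal (prenal)
Product: 12 6-chloro-5-methoxy-2,2-dimethyl-2H-chromene, via aryne 9 (not isolated), via benzoxete 10 (not isolated), via o-quinone methide 11 (not isolated)
Conditions: CsF (3 equiv), prenal (4 equiv), MeCN, 25→50 °C, slow addition of 7
Reagents that add atoms: none
Why: Fluoride attacks silicon of 7 and triflate leaves to give aryne 9; the carbonyl oxygen of prenal adds at C8a and the resulting C4a aryl anion collapses onto the carbonyl carbon to give benzoxete 10, which opens by 4π electrocyclic ring opening to the vinyl o-quinone methide 11 and closes by oxa-6π electrocyclization to 2H-chromene 12. The closest known reaction type is the annulation of arynes with α,β-unsaturated aldehydes to 2H-chromenes, related to aryne insertion into the C=O bond of formamides. The transient oxete ring closes by a stepwise, zwitterionic formal [2+2] addition, and the pyran ring closes by thermally allowed disrotatory 6π electrocyclization of the (Z)-dienone, driven by rearomatization of the benzene ring. No stereocentre is created, because C2 carries two methyl groups and the C3=C4 bond is hydrogenated later. The step needs regioselective aryne capture (O to C8a, C to C4a): the C5 methoxy group next to C4a inductively stabilizes negative charge at C4a and distorts the aryne so that nucleophiles add at the distal carbon C8a, and the C6 chlorine, meta to C4a, acts in the same sense. It also needs 1,2- and not 1,4-capture of the enal and ring closure before a second aryne adds to 11; the fully substituted β-carbon of prenal, the intramolecular 6π closure, slow addition of 7 and excess prenal should secure this.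

Step 5
Reactants: 12 6-chloro-5-methoxy-2,2-dimethyl-2H-chromene; 13 (2-tert-butoxy-2-oxoethyl)zinc bromide
Product: 14 tert-butyl 2-(5-methoxy-2,2-dimethyl-2H-chromen-6-yl)acetate
Conditions: Pd(dba)2 (cat.), Q-Phos [(C5Ph5)Fe(C5H4P(t-Bu)2)] (cat.), THF, 60 °C
Reagents that add atoms: none
Why: Negishi-type α-arylation with a Reformatsky reagent: zerovalent palladium with the bulky electron-rich phosphine inserts into the aryl C–Cl bond, the zinc enolate transmetalates and reductive elimination forms the aryl–CH2 bond under neutral conditions that leave the chromene untouched.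

Step 6
Reactants: 14 tert-butyl 2-(5-methoxy-2,2-dimethyl-2H-chromen-6-yl)acetate
Product: 15 tert-butyl 2-(5-methoxy-2,2-dimethylchroman-6-yl)acetate
Conditions: H2 (1 atm), Pd/C, EtOAc, 25 °C
Reagents that add atoms: none
Why: Heterogeneous catalytic hydrogenation saturates the cis-disubstituted styrenic C3=C4 bond and brings C4 to the CH2 level of the target, while the arene and the ester are inert.

Step 7
Reactants: 15 tert-butyl 2-(5-methoxy-2,2-dimethylchroman-6-yl)acetate
Product: 16 2-(5-methoxy-2,2-dimethylchroman-6-yl)acetic acid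
Conditions: CF3CO2H, CH2Cl2, 25 °C
Reagents that add atoms: none
Why: Acidolysis of the tert-butyl ester (loss of the tert-butyl cation as isobutene) frees the acid, and the chroman aryl ether is stable to CF3CO2H at room temperature.

Step 8
Reactants: 16 2-(5-methoxy-2,2-dimethylchroman-6-yl)acetic acid; 17 2,4-dihydroxy-6-methoxybenzaldehyde
Product: 18 5-methoxy-3-(5-methoxy-2,2-dimethylchroman-6-yl)-2-oxo-2H-chromen-7-yl acetate
Conditions: Ac2O, Et3N, 120 °C
Reagents that add atoms: acetic anhydride, CC(=O)OC(C)=O
Why: Perkin–Oglialoro condensation: the mixed anhydride of 16 acylates the ortho-hydroxyl of 17, intramolecular aldol condensation onto the aldehyde and dehydration close the pyranone ring, and the 4-hydroxyl is acetylated in passing.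

Step 9
Reactants: 18 5-methoxy-3-(5-methoxy-2,2-dimethylchroman-6-yl)-2-oxo-2H-chromen-7-yl acetate
Product: 19 7-hydroxy-5-methoxy-3-(5-methoxy-2,2-dimethyl-3,4-dihydro-2H-chromen-6-yl)-2H-chromen-2-one (target)
Conditions: K2CO3 (cat.), MeOH, 0→25 °C; then 1 M HCl
Reagents that add atoms: none
Why: Mild base-catalysed methanolysis (transesterification) removes the phenolic acetate much faster than the lactone can be opened, and acidification returns the free 7-hydroxycoumarin.

**Compound list**

1 | 4-chloro-3-methoxyphenol | COc1cc(O)ccc1Cl | starting material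
2 | 4-chloro-3-methoxyphenyl N-isopropylcarbamate | COc1cc(OC(=O)NC(C)C)ccc1Cl | intermediate
3 | 4-chloro-3-methoxyphenyl N-(tert-butyldimethylsilyl)-N-isopropylcarbamate | COc1cc(OC(=O)N(C(C)C)[Si](C)(C)C(C)(C)C)ccc1Cl | intermediate
4 | 4-chloro-3-methoxy-2-(trimethylsilyl)phenyl N-(tert-butyldimethylsilyl)-N-isopropylcarbamate | COc1c(Cl)ccc(OC(=O)N(C(C)C)[Si](C)(C)C(C)(C)C)c1[Si](C)(C)C | intermediate
5 | 4-chloro-3-methoxy-2-(trimethylsilyl)phenyl N-isopropylcarbamate | COc1c(Cl)ccc(OC(=O)NC(C)C)c1[Si](C)(C)C | intermediate
6 | 4-chloro-3-methoxy-2-(trimethylsilyl)phenol (formed as its DBU-H phenoxide) | COc1c(Cl)ccc(O)c1[Si](C)(C)C | intermediate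
7 | 4-chloro-3-methoxy-2-(trimethylsilyl)phenyl trifluoromethanesulfonate | COc1c(Cl)ccc(OS(=O)(=O)C(F)(F)F)c1[Si](C)(C)C | intermediate
8 | 3-methylbut-2-enal (prenal) | CC(C)=CC=O | starting material
9 | 4-chloro-3-methoxybenzyne (4-chloro-3-methoxy-1,2-didehydrobenzene) | COC1=C(Cl)C=CC#C1 | intermediate
10 | 4-chloro-3-methoxy-2-(2-methylprop-1-en-1-yl)-2H-benzo[b]oxete | COc1c(Cl)ccc2OC(C=C(C)C)c12 | intermediate
11 | (6Z)-4-chloro-5-methoxy-6-(3-methylbut-2-en-1-ylidene)cyclohexa-2,4-dien-1-one | CC(C)=C/C=C1\C(=O)C=CC(Cl)=C1OC | intermediate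
12 | 6-chloro-5-methoxy-2,2-dimethyl-2H-chromene | COc1c(Cl)ccc2OC(C)(C)C=Cc12 | intermediate
13 | (2-tert-butoxy-2-oxoethyl)zinc bromide | Br[Zn]CC(=O)OC(C)(C)C | starting material
14 | tert-butyl 2-(5-methoxy-2,2-dimethyl-2H-chromen-6-yl)acetate | COc1c(CC(=O)OC(C)(C)C)ccc2OC(C)(C)C=Cc12 | intermediate
15 | tert-butyl 2-(5-methoxy-2,2-dimethylchroman-6-yl)acetate | COc1c(CC(=O)OC(C)(C)C)ccc2OC(C)(C)CCc12 | intermediate
16 | 2-(5-methoxy-2,2-dimethylchroman-6-yl)acetic acid | COc1c(CC(=O)O)ccc2OC(C)(C)CCc12 | intermediate
17 | 2,4-dihydroxy-6-methoxybenzaldehyde | COc1cc(O)cc(O)c1C=O | starting material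
18 | 5-methoxy-3-(5-methoxy-2,2-dimethylchroman-6-yl)-2-oxo-2H-chromen-7-yl acetate | COc1c(-c2cc3c(OC)cc(OC(C)=O)cc3oc2=O)ccc2c1CCC(C)(C)O2 | intermediate
19 | 7-hydroxy-5-methoxy-3-(5-methoxy-2,2-dimethyl-3,4-dihydro-2H-chromen-6-yl)-2H-chromen-2-one | COc1c(-c2cc3c(OC)cc(O)cc3oc2=O)ccc2c1CCC(C)(C)O2 | target

**Step count**

Total step count: 9. Longest linear sequence: 9 steps (1 to 19); 8, 13 and 17 enter as bought partners.

**Steps most likely to fail**

Step 4. Capture of the aryne by the weakly nucleophilic enal carbonyl may lose out to fluoride-induced self-condensation of prenal, and the o-quinone methide may be intercepted by a second aryne before it ring-closes. The fallback gives up the aryne and sets out from carbamate 2, returning at chromene 12. Carbamate 2 is N-silylated to 3 and lithiated as in step 2, and the aryllithium is quenched with DMF; acidic work-up should give 4-chloro-2-formyl-3-methoxyphenyl N-isopropylcarbamate F1. Et2NH, DBU, MeCN at 40 °C should free 3-chloro-6-hydroxy-2-methoxybenzaldehyde F2. Addition of 2-methylprop-1-enylmagnesium bromide (2.5 equiv, THF, 0 °C) should give racemic 4-chloro-2-(1-hydroxy-3-methylbut-2-en-1-yl)-3-methoxyphenol F3. Warming F3 with catalytic pyridinium p-toluenesulfonate in toluene should dehydrate it to o-quinone methide 11, which closes to 12. Here the C4–C4a bond is made by directed metalation and the O1–C8a bond is the phenol C–O bond bought with 1.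

Step 5. Oxidative addition into the electron-rich, ortho-methoxy aryl chloride may be slow, and the zinc enolate may be protonated before it transmetalates. The fallback reverses the polarity of the partners; it sets out from 12 and returns at ester 14. Borylation of 12 (B2pin2, Pd2(dba)3, XPhos, KOAc, dioxane, 100 °C) should give 2-(5-methoxy-2,2-dimethyl-2H-chromen-6-yl)-4,4,5,5-tetramethyl-1,3,2-dioxaborolane F4. Coupling of F4 with tert-butyl bromoacetate (Pd(OAc)2, P(o-tol)3, K3PO4, THF/H2O, 25 °C) should then give 14.

Step 8. With a hindered ortho-methoxy arylacetic acid and an electron-rich, doubly ortho-substituted aldehyde, the hot anhydride may only acetylate both phenols, or the sequence may stall before C–C bond formation and ring closure. The fallback separates acylation from condensation and uses a benzyl protecting group; it sets out from 16 and 17 and returns at target 19. Selective alkylation of the non-chelated hydroxyl of 17 (BnBr, NaHCO3, KI, MeCN, 80 °C) should give 4-(benzyloxy)-2-hydroxy-6-methoxybenzaldehyde F5. Esterification of 16 with F5 (EDC·HCl, DMAP, CH2Cl2, 25 °C) should give 5-(benzyloxy)-2-formyl-3-methoxyphenyl 2-(5-methoxy-2,2-dimethylchroman-6-yl)acetate F6. DBU in MeCN at 25 °C should close F6 by intramolecular Knoevenagel condensation to 7-(benzyloxy)-5-methoxy-3-(5-methoxy-2,2-dimethylchroman-6-yl)-2H-chromen-2-one F7. Hydrogenolysis of F7 (H2, Pd/C, EtOAc, 25 °C) should give 19.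

**Further compounds**

F1 | step 4 | 4-chloro-2-formyl-3-methoxyphenyl N-isopropylcarbamate | COc1c(Cl)ccc(OC(=O)NC(C)C)c1C=O
F2 | step 4 | 3-chloro-6-hydroxy-2-methoxybenzaldehyde | COc1c(Cl)ccc(O)c1C=O
F3 | step 4 | racemic 4-chloro-2-(1-hydroxy-3-methylbut-2-en-1-yl)-3-methoxyphenol | COc1c(Cl)ccc(O)c1C(O)C=C(C)C
F4 | step 5 | 2-(5-methoxy-2,2-dimethyl-2H-chromen-6-yl)-4,4,5,5-tetramethyl-1,3,2-dioxaborolane | COc1c(B2OC(C)(C)C(C)(C)O2)ccc2OC(C)(C)C=Cc12
F5 | step 8 | 4-(benzyloxy)-2-hydroxy-6-methoxybenzaldehyde | COc1cc(OCc2ccccc2)cc(O)c1C=O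
F6 | step 8 | 5-(benzyloxy)-2-formyl-3-methoxyphenyl 2-(5-methoxy-2,2-dimethylchroman-6-yl)acetate | COc1cc(OCc2ccccc2)cc(OC(=O)Cc2ccc3OC(C)(C)CCc3c2OC)c1C=O
F7 | step 8 | 7-(benzyloxy)-5-methoxy-3-(5-methoxy-2,2-dimethylchroman-6-yl)-2H-chromen-2-one | COc1c(-c2cc3c(OC)cc(OCc4ccccc4)cc3oc2=O)ccc2c1CCC(C)(C)O2
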